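## Retrosynthetic overview

1. Target ⇒ its octamethyl ether. The seven-membered ring is closed last by acid (intramolecular Friedel–Crafts hydroarylation of a 2,4-dimethoxystyryl arm onto ring A); the same acid turns both cis-dihydrofurans trans, and BBr3 then frees the eight phenols in the same flask.
2. Both dihydrofuran rings ⇒ one bis(diaryldiazomethane) by a double enantioselective rhodium-carbene 1,5-C–H insertion into two 4-methoxybenzyl aryl ethers. Two rings and four stereocentres form in one operation; each benzyl group becomes C2 plus its 4-oxyphenyl ring.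
3. Bis(diazo) ⇒ bis(hydrazone) ⇒ diaryl diketone ⇒ diol from a one-flask three-component union (aryllithium + aldehyde, Br/Li exchange, second aldehyde).
4. The two aldehydes ⇒ 4-bromo-2,6-difluorobenzaldehyde (two SNAr reactions in one flask) and 2-bromo-4,6-dimethoxybenzaldehyde (ortho-demethylation, benzylation, Heck).
5. Ring order: the two dihydrofurans together (step 8), then the seven-membered carbocycle (step 9).

Labels: ring A is the benzo ring of the first dihydrobenzofuran (C2, C3; C3 carries the 3,5-dioxyphenyl group); ring B is the benzo ring of the second dihydrobenzofuran (C2', C3'), which is fused to the seven-membered ring.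

Assumption: Rh2(S-PTAD)4 (PTAD = (1-adamantyl)(phthalimido)acetate) is taken to be the catalyst antipode that gives S at both carbene carbons (C3, C3'); if the first run shows the opposite sense, Rh2(R-PTAD)4 is used and nothing else changes.

## Route

Step 1
Reactants: 1 4-bromo-2,6-difluorobenzaldehyde; 2 4-methoxybenzyl alcohol
Product: 4 4-bromo-2-methoxy-6-[(4-methoxybenzyl)oxy]benzaldehyde, via fluoro ether 3 (not isolated)
Conditions: 2 (1.0 equiv), KOt-Bu (1.0 equiv), THF, 0 °C; then NaOMe (2 equiv), MeOH, 60 °C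
Reagents that add atoms: sodium methoxide, [Na+].[O-]C
Why: Two nucleophilic aromatic substitutions (SNAr) in sequence: both fluorides are ortho to the formyl group, the first alkoxy group slows the second substitution enough for clean mono-benzylation at 0 °C, and methoxide at 60 °C then displaces the remaining fluoride; no stereocentre is formed.

Step 2
Reactants: 5 2-bromo-4,6-dimethoxybenzaldehyde
Product: 6 2-bromo-6-hydroxy-4-methoxybenzaldehyde
Conditions: BCl3 (1.2 equiv), CH2Cl2, −78 → 0 °C; H2O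
Reagents that add atoms: none
Why: Chelation-controlled Lewis acid ether cleavage: BCl3 bound to the formyl oxygen removes only the methyl group ortho to it and leaves the para methoxy group; no stereocentre.

Step 3
Reactants: 6 2-bromo-6-hydroxy-4-methoxybenzaldehyde; 7 4-methoxybenzyl chloride
Product: 8 2-bromo-4-methoxy-6-[(4-methoxybenzyl)oxy]benzaldehyde
Conditions: K2CO3, KI (cat.), DMF, 60 °C
Reagents that add atoms: none
Why: Williamson ether synthesis on the phenoxide; this benzyl group later supplies C2' and its aryl ring.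

Step 4
Reactants: 8 2-bromo-4-methoxy-6-[(4-methoxybenzyl)oxy]benzaldehyde; 9 2,4-dimethoxystyrene
Product: 10 2-[(E)-2-(2,4-dimethoxyphenyl)ethenyl]-4-methoxy-6-[(4-methoxybenzyl)oxy]benzaldehyde
Conditions: Pd(OAc)2 (5 mol%), P(o-tol)3 (10 mol%), K2CO3, DMF, 100 °C
Reagents that add atoms: none
Why: Mizoroki–Heck reaction: the bromide ortho to the formyl group adds readily to the palladium catalyst, and syn insertion followed by syn β-hydride elimination gives the E-stilbene.

Step 5
Reactants: 4 4-bromo-2-methoxy-6-[(4-methoxybenzyl)oxy]benzaldehyde; 10 2-[(E)-2-(2,4-dimethoxyphenyl)ethenyl]-4-methoxy-6-[(4-methoxybenzyl)oxy]benzaldehyde; 11 1-bromo-3,5-dimethoxybenzene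
Product: 15 (3,5-dimethoxyphenyl)[4-({2-[(E)-2-(2,4-dimethoxyphenyl)ethenyl]-4-methoxy-6-[(4-methoxybenzyl)oxy]phenyl}(hydroxy)methyl)-2-methoxy-6-[(4-methoxybenzyl)oxy]phenyl]methanol (diastereomer mixture), via aryllithium 12 (not isolated), via lithium alkoxide 13 (not isolated), via dilithio species 14 (not isolated)
Conditions: 11, n-BuLi (1.0 equiv), THF, −78 °C; 4, −78 °C; n-BuLi (1.05 equiv), −78 °C, 15 min; 10, −78 → −20 °C; H2O
Reagents that add atoms: none
Why: Bromine–lithium exchange followed by 1,2-addition of an aryllithium to an aldehyde, run twice in one flask (exchange is faster than any deprotonation at −78 °C and the first lithium alkoxide is inert); the two carbinol centres form without control and are erased in step 6.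

Step 6
Reactants: 15 the diol
Product: 16 (3,5-dimethoxyphenyl)[4-({2-[(E)-2-(2,4-dimethoxyphenyl)ethenyl]-4-methoxy-6-[(4-methoxybenzyl)oxy]phenyl}carbonyl)-2-methoxy-6-[(4-methoxybenzyl)oxy]phenyl]methanone
Conditions: Dess–Martin periodinane (2.5 equiv), CH2Cl2, 0 °C → rt
Reagents that add atoms: none
Why: Dess–Martin oxidation of two doubly benzylic secondary alcohols to diaryl ketones; the stilbene and the benzyl ethers are not touched.

Step 7
Reactants: 16 the diketone
Product: 17 bis(hydrazone) of 16 (both C=O replaced by C=N–NH2)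
Conditions: N2H4·H2O (30 equiv), AcOH (cat.), n-BuOH, 120 °C, sealed tube, argon, 48 h
Reagents that add atoms: hydrazine (used as the monohydrate), NN
Why: Hydrazone formation by condensation; heat and excess hydrazine are needed because each carbonyl group carries a 2,6-disubstituted aryl ring, and argon keeps diimide from reducing the stilbene.

Step 8
Reactants: 17 the bis(hydrazone)
Product: 19 (2R,3S)-3-(3,5-dimethoxyphenyl)-6-{(2R,3S)-4-[(E)-2-(2,4-dimethoxyphenyl)ethenyl]-6-methoxy-2-(4-methoxyphenyl)-2,3-dihydro-1-benzofuran-3-yl}-4-methoxy-2-(4-methoxyphenyl)-2,3-dihydro-1-benzofuran (both rings 2,3-cis), via bis(diazo) compound 18 (not isolated)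
Conditions: MnO2 (activated, 10 equiv), CH2Cl2, 0 °C, 1 h, dark; filtered under argon and added over 1 h to Rh2(S-PTAD)4 (2 mol%), CH2Cl2, −20 °C → rt
Reagents that add atoms: none
Why: Proposed new method: MnO2 dehydrogenates both hydrazones to diaryldiazomethanes and the chiral dirhodium tetracarboxylate turns each into a donor/donor carbene that inserts into the neighbouring ArCH2–O bond through a five-membered, hydride-shift-like transition state (the benzylic, oxygen-activated C–H is far preferred over OCH3 and over the electronically mismatched styryl alkene), the catalyst fixing C3 and C3' as S independently of the other, remote site and placing each new C2 aryl group cis (kinetic), with the mismatched diastereomer removed by chromatography so that the enantiomeric purity of 19 is statistically amplified; the closest known reaction is the enantioselective intramolecular C–H insertion of donor/donor rhodium carbenes into benzyl aryl ethers to give cis-2,3-diaryl-dihydrobenzofurans, here run at two sites of one molecule at once.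

Step 9
Reactants: 19 the bis(cis-dihydrobenzofuran)
Product: 21 CNP0154774.1, via cyclised octamethyl ether 20 (not isolated)
Conditions: TfOH (0.2 equiv), CH2Cl2, −40 → 0 °C, 2 h; then BBr3 (20 equiv), −78 °C → rt, 12 h; MeOH, H2O; reverse-phase HPLC
Reagents that add atoms: none
Why: Cationic cascade then Lewis acid ether cleavage: protonation of the styryl alkene gives a 2,4-dimethoxybenzylic cation that closes the seven-membered ring by intramolecular Friedel–Crafts alkylation at C7 of ring A (C5 is shielded by the methoxy group buttressed against C3), reversibly and therefore with the aryl group pseudo-axial, away from the peri oxygen O1 and cis to H-3' (the S centre), as in the acid-induced conversion of ε-viniferin into ampelopsin B; the same acid opens each C2–O bond through its 4-methoxybenzylic cation and recloses it trans (C3 and C3' are not touched), and BBr3 then cleaves the eight methyl ethers.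

## Compound list

1 | 4-bromo-2,6-difluorobenzaldehyde | O=Cc1c(F)cc(Br)cc1F | starting material
2 | 4-methoxybenzyl alcohol | COc1ccc(CO)cc1 | starting material
3 | 4-bromo-2-fluoro-6-[(4-methoxybenzyl)oxy]benzaldehyde | O=Cc1c(F)cc(Br)cc1OCc1ccc(OC)cc1 | intermediate
4 | 4-bromo-2-methoxy-6-[(4-methoxybenzyl)oxy]benzaldehyde | COc1cc(Br)cc(OCc2ccc(OC)cc2)c1C=O | intermediate
5 | 2-bromo-4,6-dimethoxybenzaldehyde | COc1cc(Br)c(C=O)c(OC)c1 | starting material
6 | 2-bromo-6-hydroxy-4-methoxybenzaldehyde | COc1cc(O)c(C=O)c(Br)c1 | intermediate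
7 | 4-methoxybenzyl chloride | COc1ccc(CCl)cc1 | starting material
8 | 2-bromo-4-methoxy-6-[(4-methoxybenzyl)oxy]benzaldehyde | COc1cc(Br)c(C=O)c(OCc2ccc(OC)cc2)c1 | intermediate
9 | 2,4-dimethoxystyrene | C=Cc1ccc(OC)cc1OC | starting material
10 | 2-[(E)-2-(2,4-dimethoxyphenyl)ethenyl]-4-methoxy-6-[(4-methoxybenzyl)oxy]benzaldehyde | COc1cc(/C=C/c2ccc(OC)cc2OC)c(C=O)c(OCc2ccc(OC)cc2)c1 | intermediate
11 | 1-bromo-3,5-dimethoxybenzene | COc1cc(Br)cc(OC)c1 | starting material
12 | 3,5-dimethoxyphenyllithium | COc1cc([Li])cc(OC)c1 | intermediate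
13 | lithium (4-bromo-2-methoxy-6-[(4-methoxybenzyl)oxy]phenyl)(3,5-dimethoxyphenyl)methanolate (racemic) | COc1cc(Br)cc(OCc2ccc(OC)cc2)c1C(O[Li])c1cc(OC)cc(OC)c1 | intermediate
14 | lithium (3,5-dimethoxyphenyl)(4-lithio-2-methoxy-6-[(4-methoxybenzyl)oxy]phenyl)methanolate (racemic) | COc1cc([Li])cc(OCc2ccc(OC)cc2)c1C(O[Li])c1cc(OC)cc(OC)c1 | intermediate
15 | (3,5-dimethoxyphenyl)[4-({2-[(E)-2-(2,4-dimethoxyphenyl)ethenyl]-4-methoxy-6-[(4-methoxybenzyl)oxy]phenyl}(hydroxy)methyl)-2-methoxy-6-[(4-methoxybenzyl)oxy]phenyl]methanol (diastereomer mixture) | COc1ccc(COc2cc(cc(OC)c2C(O)c2cc(OC)cc(OC)c2)C(O)c2c(cc(OC)cc2OCc2ccc(OC)cc2)/C=C/c2ccc(OC)cc2OC)cc1 | intermediate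
16 | (3,5-dimethoxyphenyl)[4-({2-[(E)-2-(2,4-dimethoxyphenyl)ethenyl]-4-methoxy-6-[(4-methoxybenzyl)oxy]phenyl}carbonyl)-2-methoxy-6-[(4-methoxybenzyl)oxy]phenyl]methanone | COc1ccc(COc2cc(cc(OC)c2C(=O)c2cc(OC)cc(OC)c2)C(=O)c2c(cc(OC)cc2OCc2ccc(OC)cc2)/C=C/c2ccc(OC)cc2OC)cc1 | intermediate
17 | bis(hydrazone) of 16 (C=N geometry not defined) | COc1ccc(COc2cc(cc(OC)c2C(=NN)c2cc(OC)cc(OC)c2)C(=NN)c2c(cc(OC)cc2OCc2ccc(OC)cc2)/C=C/c2ccc(OC)cc2OC)cc1 | intermediate
18 | bis(diazo) compound (both C=N–NH2 groups of 17 as C=N2) | COc1ccc(COc2cc(cc(OC)c2C(=[N+]=[N-])c2cc(OC)cc(OC)c2)C(=[N+]=[N-])c2c(cc(OC)cc2OCc2ccc(OC)cc2)/C=C/c2ccc(OC)cc2OC)cc1 | intermediate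
19 | (2R,3S)-3-(3,5-dimethoxyphenyl)-6-{(2R,3S)-4-[(E)-2-(2,4-dimethoxyphenyl)ethenyl]-6-methoxy-2-(4-methoxyphenyl)-2,3-dihydro-1-benzofuran-3-yl}-4-methoxy-2-(4-methoxyphenyl)-2,3-dihydro-1-benzofuran (both rings cis) | COc1ccc([C@@H]2Oc3cc(cc(OC)c3[C@@H]2c2cc(OC)cc(OC)c2)[C@H]2c3c(cc(OC)cc3O[C@H]2c2ccc(OC)cc2)/C=C/c2ccc(OC)cc2OC)cc1 | intermediate
20 | octamethyl ether of the target (same skeleton as 21; 2S,3S and 2'S,3'S trans rings, benzylic methine S; all eight OH as OMe) | COc1ccc([C@H]2Oc3c4c(cc(OC)c3[C@@H]2c2cc(OC)cc(OC)c2)[C@H]2c3c(cc(OC)cc3O[C@@H]2c2ccc(OC)cc2)C[C@H]4c2ccc(OC)cc2OC)cc1 | intermediate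
21 | CNP0154774.1: (2S,3S)-3-(3,5-dihydroxyphenyl)-2-(4-hydroxyphenyl)-2,3-dihydrobenzofuran-4-ol whose C6 is bonded to C3' of a second (2'S,3'S)-6-hydroxy-2-(4-hydroxyphenyl)-2,3-dihydrobenzofuran and whose C7 carries an (S)-CH(2,4-dihydroxyphenyl) linked through CH2 to C4' of that second ring (seven-membered carbocycle) | Oc1ccc([C@H]2Oc3c4c(cc(O)c3[C@@H]2c2cc(O)cc(O)c2)[C@H]2c3c(cc(O)cc3O[C@@H]2c2ccc(O)cc2)C[C@H]4c2ccc(O)cc2O)cc1 | target

## Step count and risks

Total step count: 9.
Longest linear sequence: 8 steps (5 → 6 → 8 → 10 → 15 → 16 → 17 → 19 → 21).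

The three steps most likely to fail:

**Step 8 (double C–H insertion).** The diazo group or carbene on ring B sits ortho to a styryl group, which may cyclise onto it instead of inserting. The fallback brings the styryl arm in after the ring closures. It sets out from 8, which is used in place of 10 in the union with the dilithio species 14 and gives the bromo diol F2. Dess–Martin oxidation gives the bromo diketone F3, hydrazine the bromo bis(hydrazone) F4, MnO2 the bromo bis(diazo) compound F5, and Rh2(S-PTAD)4 the bromo bis(cis-dihydrobenzofuran) F6. A late Heck reaction of F6 with 9 (Pd(OAc)2, SPhos, K2CO3, DMF, 110 °C) comes back to the route at 19.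

**Step 7 (hindered bis(hydrazone)).** Both carbonyl groups are flanked by a 2,6-disubstituted aryl ring and may not condense. The fallback sets out from 16: Lawesson's reagent (toluene, 90 °C) gives the bis(thioketone) F1, whose C=S groups exchange with hydrazine at room temperature. It comes back to the route at 17.

**Step 9 (cascade and global demethylation).** The ring closure could go to the wrong position of ring A at the methyl ether stage, or the product could decompose in BBr3. The fallback reverses the order. It sets out from 19: BBr3 alone (CH2Cl2, −78 → 0 °C, NaHCO3 quench; styryl units of this type survive when no protic acid is present) gives the stilbene octaphenol F7. HCl in MeOH at room temperature then closes the seven-membered ring on the free phenol, equilibrates any remaining cis ring to trans, and comes back to the route at 21.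

## Further compounds

F1 | step 7 | bis(thioketone) of 16 (both C=O as C=S) | COc1ccc(COc2cc(cc(OC)c2C(=S)c2cc(OC)cc(OC)c2)C(=S)c2c(cc(OC)cc2OCc2ccc(OC)cc2)/C=C/c2ccc(OC)cc2OC)cc1
F2 | step 8 | (3,5-dimethoxyphenyl)[4-({2-bromo-4-methoxy-6-[(4-methoxybenzyl)oxy]phenyl}(hydroxy)methyl)-2-methoxy-6-[(4-methoxybenzyl)oxy]phenyl]methanol (diastereomer mixture) | COc1ccc(COc2cc(cc(OC)c2C(O)c2cc(OC)cc(OC)c2)C(O)c2c(Br)cc(OC)cc2OCc2ccc(OC)cc2)cc1
F3 | step 8 | (3,5-dimethoxyphenyl)[4-({2-bromo-4-methoxy-6-[(4-methoxybenzyl)oxy]phenyl}carbonyl)-2-methoxy-6-[(4-methoxybenzyl)oxy]phenyl]methanone | COc1ccc(COc2cc(cc(OC)c2C(=O)c2cc(OC)cc(OC)c2)C(=O)c2c(Br)cc(OC)cc2OCc2ccc(OC)cc2)cc1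
F4 | step 8 | bis(hydrazone) of F3 | COc1ccc(COc2cc(cc(OC)c2C(=NN)c2cc(OC)cc(OC)c2)C(=NN)c2c(Br)cc(OC)cc2OCc2ccc(OC)cc2)cc1
F5 | step 8 | bis(diazo) compound from F4 | COc1ccc(COc2cc(cc(OC)c2C(=[N+]=[N-])c2cc(OC)cc(OC)c2)C(=[N+]=[N-])c2c(Br)cc(OC)cc2OCc2ccc(OC)cc2)cc1
F6 | step 8 | (2R,3S)-6-[(2R,3S)-4-bromo-6-methoxy-2-(4-methoxyphenyl)-2,3-dihydro-1-benzofuran-3-yl]-3-(3,5-dimethoxyphenyl)-4-methoxy-2-(4-methoxyphenyl)-2,3-dihydro-1-benzofuran (both rings cis) | COc1ccc([C@@H]2Oc3cc(cc(OC)c3[C@@H]2c2cc(OC)cc(OC)c2)[C@H]2c3c(Br)cc(OC)cc3O[C@H]2c2ccc(OC)cc2)cc1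
F7 | step 9 | (2S,3S)-3-(3,5-dihydroxyphenyl)-6-{(2S,3S)-4-[(E)-2-(2,4-dihydroxyphenyl)ethenyl]-6-hydroxy-2-(4-hydroxyphenyl)-2,3-dihydro-1-benzofuran-3-yl}-2-(4-hydroxyphenyl)-2,3-dihydro-1-benzofuran-4-ol (both rings trans) | Oc1ccc([C@H]2Oc3cc(cc(O)c3[C@@H]2c2cc(O)cc(O)c2)[C@H]2c3c(cc(O)cc3O[C@@H]2c2ccc(O)cc2)/C=C/c2ccc(O)cc2O)cc1
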